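## Retrosynthetic overview

1. Numbering follows the eremophilane skeleton. Ring A is C5–C6–C7–C8–C9–C10 (the enedione ring), ring B is C1–C2–C3–C4–C5–C10, and β is the face of the C5 methyl group. The last disconnections are the C9 angelate, the C3 acetate and three silyl ethers.
2. C6=C7 and the C7 acetyl group come from E1cB loss of ethanol from a 6-ethoxy-7-acetyl ketone. That ketone is made by aldol addition of acetaldehyde at C7 followed by oxidation.
3. The key disconnection is C5–C6 and C9–C10. Ring A arises from the four-membered ring (C6, C7, C8, C9) of a 2-silyloxy-3-ethoxycyclobutanone: a Lewis acid breaks its C6–C9 bond and the C5=C10 silyl enol ether of ring B is inserted (two-atom ring expansion, formal [4+2]). This sets C5, C9 and C10 in one operation.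
4. Enabling feature: in ring A the C8 carbonyl lies 1,3 to both C6 (enone β-carbon, aldehyde oxidation level) and C10 (tertiary carbinol), and C9 carries oxygen. C6–C7–C8–C9 is therefore the 1,4-dipole stored in a donor–acceptor cyclobutanone, and C5/C10 is the α-carbon/carbonyl pair of a ring B ketone.
5. Order of rings: ring B is bought (2,3-dimethylcyclohexenone; C3 is set by CBS reduction, C4 by face-selective hydrosilylation), the cyclobutanone comes from a ketene [2+2], and ring A is formed last.

Key step: step 8

Remark on the chemistry: C6 of the key-step adduct, and the new centres of the aldol adduct and of the diketone made from it, are transient. The first is drawn with the expected equatorial ethoxy group and the others are left open, because all become sp2 before the end.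

Abbreviations: TBS = tert-butyldimethylsilyl, TES = triethylsilyl.

## Route

Step 1
Reactants: 1 2,3-dimethylcyclohex-2-en-1-one
Product: 2 2,3-dimethylcyclohex-2-ene-1,4-dione
Conditions: Rh2(cap)4 (cap = caprolactamate, 1 mol %), t-BuOOH (70 % aq.), ClCH2CH2Cl, 40 °C
Reagents that add atoms: tert-butyl hydroperoxide, CC(C)(C)OO
Why: Allylic oxidation of an enone to the 1,4-enedione by tert-butylperoxyl radicals, in which the ring CH2 next to the alkene offers the weakest C–H bond and the base-free medium holds back tautomerisation of 2 to the hydroquinone.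

Step 2
Reactants: 2 2,3-dimethylcyclohex-2-ene-1,4-dione
Product: 3 (4S)-4-hydroxy-2,3-dimethylcyclohex-2-en-1-one
Conditions: (R)-Me-CBS oxazaborolidine (15 mol %), catecholborane (1.05 equiv), toluene, −78 °C; MeOH, aqueous work-up
Reagents that add atoms: none
Why: Corey–Bakshi–Shibata reduction, in which the two carbonyl groups are equivalent, the fully substituted alkene carbon is the large flank and CH2 the small one, so the (R)-catalyst should give the (S)-carbinol (C3 of the target), and the product is no longer an enedione and is reduced much more slowly.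

Step 3
Reactants: 3 (4S)-4-hydroxy-2,3-dimethylcyclohex-2-en-1-one
Product: 4 (4S)-4-(TBSO)-2,3-dimethylcyclohex-2-en-1-one
Conditions: TBSCl, imidazole, DMF, rt
Reagents that add atoms: tert-butyldimethylsilyl chloride, CC(C)(C)[Si](C)(C)Cl
Why: Standard silyl ether formation that leaves the stereocentre untouched and supplies the bulky group needed for face control in step 4.

Step 4
Reactants: 4 (4S)-4-(TBSO)-2,3-dimethylcyclohex-2-en-1-one
Product: 5 tert-butyl{[(1S,2R)-2,3-dimethyl-4-(triethylsilyloxy)cyclohex-3-en-1-yl]oxy}dimethylsilane (ring B enol ether C5=C10; C3-OTBS and C4-methyl cis)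
Conditions: RhCl(PPh3)3 (2 mol %), Et3SiH, THF, 55 °C
Reagents that add atoms: triethylsilane, CC[SiH](CC)CC
Why: Rhodium-catalysed 1,4-hydrosilylation of an enone gives the tetrasubstituted silyl enol ether regiospecifically, and because A1,2 strain with the vinylic methyl pushes the OTBS group pseudoaxial, hydrogen should reach C4 from the opposite face and set the C4 methyl cis to the C3 oxygen.

Step 5
Reactants: 6 glycolic acid
Product: 7 tert-butyldimethylsilyl (tert-butyldimethylsilyloxy)acetate
Conditions: TBSCl (2.2 equiv), imidazole, DMF, rt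
Reagents that add atoms: tert-butyldimethylsilyl chloride, CC(C)(C)[Si](C)(C)Cl
Why: Exhaustive silylation of a hydroxy acid gives the silyl ether and silyl ester in one operation.

Step 6
Reactants: 7 tert-butyldimethylsilyl (tert-butyldimethylsilyloxy)acetate
Product: 8 (tert-butyldimethylsilyloxy)acetyl chloride
Conditions: (COCl)2, DMF (cat.), CH2Cl2, 0 °C to rt
Reagents that add atoms: oxalyl chloride, O=C(Cl)C(=O)Cl
Why: Direct conversion of a silyl ester into the acid chloride with the Vilsmeier reagent releases no HCl, so the silyl ether survives.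

Step 7
Reactants: 8 (tert-butyldimethylsilyloxy)acetyl chloride; 9 ethyl vinyl ether
Product: 11 2-(tert-butyldimethylsilyloxy)-3-ethoxycyclobutan-1-one (racemic cis/trans mixture), via silyloxyketene 10 (not isolated)
Conditions: Et3N (slow addition), neat ethyl vinyl ether (excess), reflux
Reagents that add atoms: none
Why: Dehydrochlorination to the ketene and ketene–enol ether [2+2] cycloaddition, in which the nucleophilic CH2 terminus bonds to the ketene carbonyl carbon so that the ethoxy carbon ends up next to the silyloxy carbon, and the stereoisomer mixture does not matter because both centres are erased in step 8.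

Step 8
Reactants: 5 ring B silyl enol ether; 11 2-(tert-butyldimethylsilyloxy)-3-ethoxycyclobutan-1-one
Product: 12 6β-ethoxy-4β,5β-dimethyl-3β,9α-bis(TBSO)-10β-(TESO)-cis-decalin-8-one
Conditions: EtAlCl2 (1.5 equiv), CH2Cl2, −78 to −40 °C; aq. NaHCO3
Reagents that add atoms: none
Why: Proposed new method: EtAlCl2 binds the C8 carbonyl of 11, and the push of the ethoxy oxygen together with the pull of the forming aluminium enolate breaks the strained C6–C9 bond to a 1,4-dipole (oxocarbenium ion at C6, α-silyloxy enolate at C9); enol ether carbon C5 of 5 adds to C6 in a Mukaiyama-type step and C9 then attacks the silyl-activated C10 carbonyl, so that C5 and C10 are inserted into the four-membered ring, which becomes six-membered ring A with the silyl group kept on the C10 oxygen. The closest known reaction type is the Lewis-acid-promoted formal [4+2] cycloaddition of 3-alkoxycyclobutanones with silyl enol ethers to 3-alkoxy-5-silyloxycyclohexanones, in which the more substituted C2–C3 bond of the cyclobutanone breaks; not yet shown are a 2-silyloxy group on the cyclobutanone and a tetrasubstituted ring enol ether as partner. Ring A is the only ring closed, by a 6-(enolendo)-exo-trig aldol addition through a chair in which the new C6 arm is axial on ring B, the geometry of Robinson-type ketol formation, which leads to the cis-fused decalin. C5 is controlled by C4, since A1,2 strain with the C5 methyl holds the C4 methyl pseudoaxial on the β face and C6 enters axially from the α face (cis-4,5-dimethyl); C10 is controlled by C5, since the axial arm reaches the carbonyl only from the α face and leaves oxygen β; C9 is controlled by the chair, the silyloxy group taking the equatorial α site because the axial β site is syn-axial to the C5 methyl (this is also the more stable epimer next to the ketone); C6 is expected with equatorial ethoxy and is erased in step 10. The step needs bond selectivity in 11, and this is secured by the C9 silyloxy group, which makes C6–C9 the more substituted and more crowded bond and stabilises the developing enolate inductively, while the CH2 side has neither help. Both stereocentres of 11 become planar in the dipole, so the racemic cis/trans mixture should converge on one product and all absolute control comes from 5.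

Step 9
Reactants: 12 cis-decalin-8-one from step 8; 13 acetaldehyde
Product: 14 7-(1-hydroxyethyl) derivative of 12 (mixture at C7 and at the carbinol carbon)
Conditions: LiN(iPr)2, THF, −78 °C; MeCHO; AcOH quench at −78 °C
Reagents that add atoms: none
Why: Kinetic lithium enolate aldol addition, in which the base takes the accessible C7 proton rather than the C9 methine shielded by OTBS and the fully substituted C10, β-alkoxide loss is slow at −78 °C, and the two new centres are of no consequence because both become sp2 in step 10.

Step 10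
Reactants: 14 7-(1-hydroxyethyl) ketone
Product: 16 7-acetyl-4β,5β-dimethyl-3β,9α-bis(TBSO)-10β-(TESO)-cis-decal-6-en-8-one, via 1,3-diketone 15 (not isolated)
Conditions: Dess–Martin periodinane, pyridine, CH2Cl2, 0 °C to rt; then DBU, 4 Å MS, rt
Reagents that add atoms: none
Why: Dess–Martin oxidation followed by E1cB elimination, in which only the doubly activated C7–H is acidic enough for DBU, A1,3 strain with the acetyl enolate turns the C6 ethoxy group pseudoaxial for departure, the C10 silyl ether (which would need C9 deprotonation) stays, and C5 bears no hydrogen so the alkene can only be C6=C7.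

Step 11
Reactants: 16 tris-silyl enedione
Product: 17 7-acetyl-3β,9α,10β-trihydroxy-4β,5β-dimethyl-cis-decal-6-en-8-one
Conditions: HF·pyridine, THF, 0 °C to rt
Reagents that add atoms: none
Why: Acidic fluoride cleaves all three silyl ethers without base, so retro-aldol cleavage and β-elimination of the C8/C10 ketol are avoided and no stereocentre is touched.

Step 12
Reactants: 17 triol
Product: 18 3β-acetoxy-7-acetyl-9α,10β-dihydroxy-4β,5β-dimethyl-cis-decal-6-en-8-one
Conditions: Ac2O (1.1 equiv), pyridine, CH2Cl2, 0 °C
Reagents that add atoms: acetic anhydride, CC(=O)OC(C)=O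
Why: Chemoselective acylation, in which the C3 hydroxyl is an ordinary secondary alcohol whereas the C9 hydroxyl is hydrogen-bonded to the C8 carbonyl and wedged against the fully substituted C10 and the C10 hydroxyl is tertiary, so one equivalent of anhydride should stop at the 3-acetate.

Step 13
Reactants: 18 3-acetate diol; 19 angelic acid ((Z)-2-methylbut-2-enoic acid)
Product: 21 target CNP0196241.1, via angelic trichlorobenzoic anhydride 20 (not isolated)
Conditions: 2,4,6-Cl3C6H2COCl, Et3N, toluene, rt; then 18, 75 °C
Reagents that add atoms: none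
Why: Yamaguchi mixed-anhydride esterification without a nucleophilic catalyst, the standard way to transfer the angeloyl group without Z to E isomerisation, acylates the secondary C9 hydroxyl with retention while the tertiary C10 hydroxyl does not react.

## Compound list

1 | 2,3-dimethylcyclohex-2-en-1-one | CC1=C(C)C(=O)CCC1 | starting material
2 | 2,3-dimethylcyclohex-2-ene-1,4-dione | CC1=C(C)C(=O)CCC1=O | intermediate
3 | (4S)-4-hydroxy-2,3-dimethylcyclohex-2-en-1-one | O=C1CC[C@H](O)C(C)=C1C | intermediate
4 | (4S)-4-(tert-butyldimethylsilyloxy)-2,3-dimethylcyclohex-2-en-1-one | O=C1CC[C@H](O[Si](C)(C)C(C)(C)C)C(C)=C1C | intermediate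
5 | tert-butyl{[(1S,2R)-2,3-dimethyl-4-(triethylsilyloxy)cyclohex-3-en-1-yl]oxy}dimethylsilane | CC[Si](CC)(CC)OC1=C(C)[C@@H](C)[C@@H](O[Si](C)(C)C(C)(C)C)CC1 | intermediate
6 | glycolic acid | OCC(=O)O | starting material
7 | tert-butyldimethylsilyl (tert-butyldimethylsilyloxy)acetate | CC(C)(C)[Si](C)(C)OCC(=O)O[Si](C)(C)C(C)(C)C | intermediate
8 | (tert-butyldimethylsilyloxy)acetyl chloride | CC(C)(C)[Si](C)(C)OCC(=O)Cl | intermediate
9 | ethyl vinyl ether | C=COCC | starting material
10 | (tert-butyldimethylsilyloxy)ketene (not isolated) | CC(C)(C)[Si](C)(C)OC=C=O | intermediate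
11 | 2-(tert-butyldimethylsilyloxy)-3-ethoxycyclobutan-1-one, racemic cis/trans mixture | CCOC1CC(=O)C1O[Si](C)(C)C(C)(C)C | intermediate
12 | (3S,4R,5S,6R,9S,10R)-6β-ethoxy-4β,5β-dimethyl-3β,9α-bis(TBSO)-10β-(TESO)-cis-decalin-8-one | CC(C)(C)[Si](C)(C)O[C@@H]1C(=O)C[C@@H](OCC)[C@]2(C)[C@@H](C)[C@@H](O[Si](C)(C)C(C)(C)C)CC[C@]12O[Si](CC)(CC)CC | intermediate
13 | acetaldehyde | CC=O | starting material
14 | 7-(1-hydroxyethyl) derivative of 12, open at C7 and at the carbinol carbon | CC(C)(C)[Si](C)(C)O[C@@H]1C(=O)C(C(C)O)[C@@H](OCC)[C@]2(C)[C@@H](C)[C@@H](O[Si](C)(C)C(C)(C)C)CC[C@]12O[Si](CC)(CC)CC | intermediate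
15 | 7-acetyl-6β-ethoxy ketone (1,3-diketone, open at C7, not isolated) | CC(C)(C)[Si](C)(C)O[C@@H]1C(=O)C(C(C)=O)[C@@H](OCC)[C@]2(C)[C@@H](C)[C@@H](O[Si](C)(C)C(C)(C)C)CC[C@]12O[Si](CC)(CC)CC | intermediate
16 | (3S,4R,5R,9S,10R)-7-acetyl-4β,5β-dimethyl-3β,9α-bis(TBSO)-10β-(TESO)-cis-decal-6-en-8-one | CC(C)(C)[Si](C)(C)O[C@@H]1C(=O)C(C(C)=O)=C[C@]2(C)[C@@H](C)[C@@H](O[Si](C)(C)C(C)(C)C)CC[C@]12O[Si](CC)(CC)CC | intermediate
17 | (3S,4R,5R,9S,10R)-7-acetyl-3β,9α,10β-trihydroxy-4β,5β-dimethyl-cis-decal-6-en-8-one | O[C@@H]1C(=O)C(C(C)=O)=C[C@]2(C)[C@@H](C)[C@@H](O)CC[C@]12O | intermediate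
18 | (3S,4R,5R,9S,10R)-3β-acetoxy-7-acetyl-9α,10β-dihydroxy-4β,5β-dimethyl-cis-decal-6-en-8-one | O[C@@H]1C(=O)C(C(C)=O)=C[C@]2(C)[C@@H](C)[C@@H](OC(C)=O)CC[C@]12O | intermediate
19 | angelic acid, (Z)-2-methylbut-2-enoic acid | C/C=C(/C)C(=O)O | starting material
20 | angelic 2,4,6-trichlorobenzoic anhydride (not isolated) | C/C=C(/C)C(=O)OC(=O)c1c(Cl)cc(Cl)cc1Cl | intermediate
21 | CNP0196241.1, (3S,4R,5R,9S,10R)-3β-acetoxy-7-acetyl-9α-angeloyloxy-10β-hydroxy-4β,5β-dimethyl-cis-decal-6-en-8-one | C/C=C(/C)C(=O)O[C@@H]1C(=O)C(C(C)=O)=C[C@]2(C)[C@@H](C)[C@@H](OC(C)=O)CC[C@]12O | target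

## Step count and risks

Total step count: 13. Longest linear sequence: 10 steps (steps 1–4 and 8–13).

**Step 8 (key step).**
- What may go wrong:
  - heterolysis of the CH2-side ring bond of the cyclobutanone instead of C6–C9, which would give annulation with the wrong orientation;
  - stalling after the first C–C bond, through silyl transfer to the enolate before the crowded aldol closure;
  - weak facial control at C5.
- Fallback (known chemistry, sets out from 5, comes back at 16):
  - 5 is combined under the same EtAlCl2 conditions with commercial, symmetrical 3-(benzyloxy)cyclobutan-1-one. This is the established formal [4+2], in which both breakable bonds are equivalent, and it should give the 9-unsubstituted 6β-benzyloxy cis-decalone F1.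
  - DBU removes benzyl alcohol to give the enone F2. The C10 silyl ether lies equatorial on ring A and is not aligned for loss.
  - LiN(SiMe3)2 followed by 2-(phenylsulfonyl)-3-phenyloxaziridine hydroxylates the only enolisable position, C9, from the α face away from the axial C5 methyl, giving the 9α-hydroxy enone F3.
  - TBSOTf and 2,6-lutidine give the 9α-silyl ether F4.
  - I2 in pyridine gives the 7-iodo enone F5.
  - Stille coupling with tributyl(1-ethoxyvinyl)stannane under PdCl2(PPh3)2 gives the 7-(1-ethoxyvinyl) enone F6, and dilute HCl hydrolyses it to 16.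

**Step 4.**
- What may go wrong: sluggish turnover or competing 1,2-addition on the tetrasubstituted enone, and erosion of face selectivity at C4.
- Fallback (sets out from 4, comes back at 5): hydrogenation over Pd/C adds hydrogen to the face away from the OTBS group and gives the saturated all-cis ketone F7, whose C5 centre is of no consequence. Et3SiCl, NaI and Et3N in MeCN under equilibrating conditions then give the more substituted enol ether 5.

**Step 1.**
- What may go wrong: tautomerisation of the enedione to the hydroquinone with over-oxidation to the quinone, and radical attack at the methyl groups.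
- Fallback (sets out from 1, comes back at 2): TBSOTf and Et3N convert 1 into the linear silyl dienol ether F8. mCPBA oxidises its remote double bond (vinylogous Rubottom oxidation) to the racemic γ-hydroxy enone F9. Dess–Martin periodinane then gives 2 under neutral conditions.

Further compounds
F1 | step 8 | 6β-benzyloxy-4β,5β-dimethyl-3β-(TBSO)-10β-(TESO)-cis-decalin-8-one | C1C(=O)C[C@@H](OCc3ccccc3)[C@]2(C)[C@@H](C)[C@@H](O[Si](C)(C)C(C)(C)C)CC[C@]12O[Si](CC)(CC)CC
F2 | step 8 | 4β,5β-dimethyl-3β-(TBSO)-10β-(TESO)-cis-decal-6-en-8-one | C1C(=O)C=C[C@]2(C)[C@@H](C)[C@@H](O[Si](C)(C)C(C)(C)C)CC[C@]12O[Si](CC)(CC)CC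
F3 | step 8 | 9α-hydroxy-4β,5β-dimethyl-3β-(TBSO)-10β-(TESO)-cis-decal-6-en-8-one | O[C@@H]1C(=O)C=C[C@]2(C)[C@@H](C)[C@@H](O[Si](C)(C)C(C)(C)C)CC[C@]12O[Si](CC)(CC)CC
F4 | step 8 | 4β,5β-dimethyl-3β,9α-bis(TBSO)-10β-(TESO)-cis-decal-6-en-8-one | CC(C)(C)[Si](C)(C)O[C@@H]1C(=O)C=C[C@]2(C)[C@@H](C)[C@@H](O[Si](C)(C)C(C)(C)C)CC[C@]12O[Si](CC)(CC)CC
F5 | step 8 | 7-iodo-4β,5β-dimethyl-3β,9α-bis(TBSO)-10β-(TESO)-cis-decal-6-en-8-one | CC(C)(C)[Si](C)(C)O[C@@H]1C(=O)C(I)=C[C@]2(C)[C@@H](C)[C@@H](O[Si](C)(C)C(C)(C)C)CC[C@]12O[Si](CC)(CC)CC
F6 | step 8 | 7-(1-ethoxyvinyl)-4β,5β-dimethyl-3β,9α-bis(TBSO)-10β-(TESO)-cis-decal-6-en-8-one | CC(C)(C)[Si](C)(C)O[C@@H]1C(=O)C(C(=C)OCC)=C[C@]2(C)[C@@H](C)[C@@H](O[Si](C)(C)C(C)(C)C)CC[C@]12O[Si](CC)(CC)CC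
F7 | step 4 | all-cis 4-(TBSO)-2,3-dimethylcyclohexan-1-one | O=C1CC[C@H](O[Si](C)(C)C(C)(C)C)[C@H](C)[C@@H]1C
F8 | step 1 | 1-(tert-butyldimethylsilyloxy)-2,3-dimethylcyclohexa-1,3-diene | CC1=C(O[Si](C)(C)C(C)(C)C)CCC=C1C
F9 | step 1 | racemic 4-hydroxy-2,3-dimethylcyclohex-2-en-1-one | O=C1CCC(O)C(C)=C1C
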